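The data were generated by integration with constants of no real substance.

Target is the thing to watch in the first hours: its lag and early slope give rough readings of two frequencies, that of regeneration and that of the substrate step.

common to all: spent carrier 10 mM; added ligand 57 mM

| flask | substrate | salt in the second phase | capture agent | remark | time | volume of the second phase over the first |
|---|---|---|---|---|---|---|
| midnight | 0.20 M | 0.16 M | 0.060 M | run made earlier |  |  |
| larch | 0.20 M | 0.240 M | 0.0600 M |  | 10 h | 0.50 |
| ash | 0.60 M | 0.240 M | 0.0600 M |  | 10 h | 0.50 |
| cedar | 2.0 M | 0.240 M | 0.0600 M |  | 10 h | 0.50 |

midnight run (percent of the substrate charged)

| time / h | target / % | substrate / % |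
|---|---|---|
| 0.500 | 0.3 | 99.1 |
| 1.50 | 2.7 | 97.7 |
| 3.00 | 4.6 | 95.2 |
| 4.00 | 5.6 | 94.9 |
| 6.00 | 6.5 | 91.7 |

(each reading ± 0.5 percentage points)

- a species is counted by the substrate in it: one side product counts as two
- in the second phase: salt in the second phase, spent salt in the second phase; everything else is in the first
- charges count per volume of the first phase; a concentration in a rate is the amount of a species over the volume of its own phase; every rate counts per litre of the first phase
- candidate steps: substrate + fresh carrier -> target + spent carrier; spent carrier + salt in the second phase <-> fresh carrier + spent salt in the second phase; substrate + target -> side product; added ligand + fresh carrier <-> idle complex; spent carrier + capture agent -> trapped intermediate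
- the earlier runs hold the two phases in the same ratio of volumes as the flask asked about
- "hardly changes" means that all values lie within two and a half points (for a concentration: within two and a half percent of the largest)

- [target] at the end for larch, ash, cedar, in this order
- how the row runs (falls, then rises / hardly changes / rises, then falls / falls all the way / rises all the way)

Two numbers in midnight did not go together. Target grew at 4.80 mM/h early and at 0.900 mM/h late, far slower, yet 91.7% of the substrate still stood. So I read the rate as following c(fresh carrier), not c(substrate).

Midnight was charged with spent carrier, and its early slope extrapolated back to a lag of 0.375 h. I took the inverse, 2.67 /h, as the regeneration frequency, and the slope per carrier charged, 0.480 /h, as the frequency of the substrate step. With a scatter of 0.5 percentage points both are rough readings.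

Scaling regeneration to the salt of larch gave 1.67 M, the crossover concentration: the c(substrate) at which the substrate step keeps pace with regeneration. Well below it the substrate step is the rate-limiting step and the rate is pseudo-first-order in substrate; above it the order falls towards zero. I reckoned c(fresh carrier)/c(spent carrier) as crossover over c(substrate): 8.33 for larch and 0.833 for cedar. Making per carrier should gain 2.47 from larch to ash, and 5.09 from larch to cedar.

The forecast gave 0.018 M, 0.013 M and 0.0035 M, a row that falls all the way, on the ground that “More substrate mainly speeds formation slightly but destroys more target”. My gain to ash is not slight, so I differed on the first step.

The flasks gave 0.0191 M, 0.0274 M and 0.0131 M: the row rises, then falls.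

    substrate + fresh carrier → target + spent carrier (k = 0.0480 /M/min)
    spent carrier + salt in the second phase ⇌ fresh carrier + spent salt in the second phase (K = 1.20, k = 0.160 /M/min)
    substrate + target → side product (k = 0.00200 /M/min)
    added ligand + fresh carrier ⇌ idle complex (K = 240 /M, k = 0.0250 /M/min)
    spent carrier + capture agent → trapped intermediate (k = 0.150 /M/min)

At 5.00 h c(fresh carrier)/c(spent carrier) stood at 5.31 in larch, against my 8.33, and at 0.581 in cedar, against my 0.833. The lifetime of target against substrate, the inverse of the side-product rate constant times c(substrate) as charged, was 41.7 h in larch, longer than the run, and 4.17 h in cedar, shorter than the run; the row turned at 0.59 M.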